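**Strategy.** Ring B is closed around its C6=C7 edge. A keto ester whose C5 carbonyl is locked between the quaternary carbons C4 and C10 (no α-hydrogen) and whose C8 is the α-carbon of the C17 ester receives both carbons of an acetyl donor in one pot: Claisen acylation forms C7–C8, then the γ-dianion closes C6–C5 by aldol addition and dehydration. In the resulting ring B enone C8 lies between two carbonyls and settles as the equatorial ester; C5–H and the C6=C7 alkene follow by carbonyl reduction and allylic diazene transposition. C9 and C10 are set earlier by iridium-catalysed allylation, and the side chain is attached last by Suzuki–Miyaura coupling.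

Key step: step 4

Remark on numbering: carbon labels follow the labdane convention (ring A: C1–C5 and C10; ring B: C5–C10; side chain C11–C16; C17 is the ester carbon on C8).

Assumption: in step 2 the ligand antipode is the one that gives (S) at C9, and the enolate face is taken to follow the staggered open approach described there; if the opposite relative sense is found, the first fallback applies.

Step 1
Reactants: 1 (but-3-en-1-yloxy)(tert-butyl)dimethylsilane; 2 allyl methyl carbonate
Product: 3 (E)-5-[(tert-butyldimethylsilyl)oxy]pent-2-en-1-yl methyl carbonate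
Conditions: second-generation Grubbs catalyst (3 mol %), 2 (3 equiv), CH2Cl2, 40 °C
Reagents that add atoms: none
Why: Olefin cross-metathesis of two terminal alkenes with loss of ethylene should give mainly the E alkene, and the excess of the cheap carbonate 2 suppresses homodimerisation of 1.

Step 2
Reactants: 4 2,2,6-trimethylcyclohexan-1-one; 3 (E)-5-[(tert-butyldimethylsilyl)oxy]pent-2-en-1-yl methyl carbonate
Product: 5 (S)-2-[(S)-5-[(tert-butyldimethylsilyl)oxy]pent-1-en-3-yl]-2,6,6-trimethylcyclohexan-1-one
Conditions: [Ir(cod)Cl]2 (2 mol %), binaphthol-derived N,N-bis(1-arylethyl)phosphoramidite (4 mol %, antipode as in the assumption), Ba(OtBu)2 (0.6 equiv), THF, 5 °C; then aq. NH4Cl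
Reagents that add atoms: none
Why: Iridium-catalysed asymmetric allylic alkylation (branch-selective Tsuji–Trost type) of the barium enolate of 4, which can form only toward C10 because C4 is quaternary: the enolate attacks the substituted allyl terminus on the face opposite the metal, so the ligand sets C9, while the staggered approach that puts the enolate methyl anti to the allylic hydrogen and the enolate C–O bond anti to the vinyl group should set C10 relative to C9.

Step 3
Reactants: 5 (S)-2-[(S)-5-[(tert-butyldimethylsilyl)oxy]pent-1-en-3-yl]-2,6,6-trimethylcyclohexan-1-one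
Product: 7 methyl (S)-3-[(S)-1,3,3-trimethyl-2-oxocyclohexyl]pent-4-enoate, via carboxylic acid 6 (not isolated)
Conditions: CrO3, H2SO4, acetone–H2O, 0 °C; then TMSCHN2, MeOH–PhMe, 0 to 23 °C
Reagents that add atoms: water, O; trimethylsilyldiazomethane, C[Si](C)(C)C=[N+]=[N-]
Why: Jones oxidation cleaves the primary silyl ether and oxidises the freed alcohol through the aldehyde hydrate to the acid, which trimethylsilyldiazomethane esterifies without base, so the hindered ketone, the vinyl group and the C9 and C10 centres are left untouched.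

Step 4
Reactants: 7 methyl (S)-3-[(S)-1,3,3-trimethyl-2-oxocyclohexyl]pent-4-enoate; 8 1-acetylimidazole
Product: 11 methyl (1R,2R,8aS)-1-ethenyl-5,5,8a-trimethyl-3-oxo-1,2,3,5,6,7,8,8a-octahydronaphthalene-2-carboxylate, via beta-keto ester 9 (not isolated), via aldol adduct 10 (not isolated)
Conditions: LiN(iPr)2 (1.05 equiv), THF, −78 °C; 8 (1.1 equiv), −78 to 0 °C; LiN(iPr)2 (2.3 equiv), −78 to 0 °C; AcOH; then p-TsOH·H2O (cat.), PhMe, 60 °C
Reagents that add atoms: none
Why: The lithium enolate of the C17 ester, the only enolate that can form because the C5 ketone lies between the quaternary carbons C4 and C10, is C-acylated by 8 (crossed Claisen condensation, C7–C8), and the expelled imidazolide deprotonates beta-keto ester 9 so that no enolate is wasted. Excess amide base then removes a proton from the acetyl methyl group to give the γ-dianion, whose terminal carbon adds to the C5 ketone (intramolecular aldol addition, C6–C5), and acid eliminates water from the tertiary aldol 10 to the conjugated enone. The closest known reaction type is the acylation and γ-dianion aldol chemistry of acetoacetates, used here as a Robinson-type annulation in which an acetyl group supplies C6 and C7; ring B closes in the 6-(enolendo)-exo-trig mode. C8 is the only new stereocentre that survives, and because it sits between the ketone and the ester it equilibrates through the enol to the equatorial ester, trans to the C9 vinyl group and away from the axial C10 methyl. The step needs C- over O-acylation and reaction at C8 and C6 only, which the lack of α-hydrogens at C5 and the masking of C8 as its enolate during the second deprotonation secure.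

Step 5
Reactants: 11 methyl (1R,2R,8aS)-1-ethenyl-5,5,8a-trimethyl-3-oxo-1,2,3,5,6,7,8,8a-octahydronaphthalene-2-carboxylate
Product: 12 methyl (1R,2R,3R,8aS)-1-ethenyl-3-hydroxy-5,5,8a-trimethyl-1,2,3,5,6,7,8,8a-octahydronaphthalene-2-carboxylate
Conditions: NaBH4, CeCl3·7H2O, MeOH, −40 °C
Reagents that add atoms: none
Why: Luche reduction: cerium-assisted 1,2-hydride delivery to the keto tautomer from the axial face opposite the C10 methyl should give the equatorial C7 alcohol cis to that methyl, while C8 stays the equatorial ester.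

Step 6
Reactants: 12 methyl (1R,2R,3R,8aS)-1-ethenyl-3-hydroxy-5,5,8a-trimethyl-1,2,3,5,6,7,8,8a-octahydronaphthalene-2-carboxylate
Product: 15 methyl (1R,2S,4aR,8aS)-1-ethenyl-5,5,8a-trimethyl-1,2,4a,5,6,7,8,8a-octahydronaphthalene-2-carboxylate, via sulfonylhydrazone adduct 13 (not isolated), via allylic diazene 14 (not isolated)
Conditions: N-isopropylidene-N'-(2-nitrobenzenesulfonyl)hydrazine (IPNBSH), PPh3, DEAD, THF, 0 to 23 °C; then CF3CH2OH–H2O (1:1), 23 °C
Reagents that add atoms: none
Why: Mitsunobu displacement at C7 by the sulfonyl hydrazide with inversion, hydrolysis to the monoalkyl diazene and its retro-ene loss of nitrogen transfer hydrogen to C5 on the face that now carries nitrogen, anti to the C10 methyl, which sets the trans ring fusion and moves the alkene to C6=C7 without any base that could touch C8.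

Step 7
Reactants: 16 methyl 4-hydroxybut-2-ynoate
Product: 17 methyl (Z)-4-hydroxy-3-iodobut-2-enoate
Conditions: NaI, AcOH, 80 °C
Reagents that add atoms: sodium iodide, [Na+].[I-]
Why: Hydroiodination of the ynoate by conjugate attack of iodide and anti protonation should give the Z iodide with iodine cis to the ester, an isomer that cannot lactonise.

Step 8
Reactants: 17 methyl (Z)-4-hydroxy-3-iodobut-2-enoate
Product: 18 methyl (Z)-4-acetoxy-3-iodobut-2-enoate
Conditions: Ac2O, pyridine, DMAP (cat.), CH2Cl2, 0 to 23 °C
Reagents that add atoms: acetic anhydride, CC(=O)OC(C)=O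
Why: Nucleophile-catalysed acetylation of the primary allylic alcohol leaves the vinyl iodide and the ester unchanged.

Step 9
Reactants: 15 methyl (1R,2S,4aR,8aS)-1-ethenyl-5,5,8a-trimethyl-1,2,4a,5,6,7,8,8a-octahydronaphthalene-2-carboxylate; 18 methyl (Z)-4-acetoxy-3-iodobut-2-enoate
Product: 20 methyl (1R,2S,4aR,8aS)-1-[(3E)-3-(acetoxymethyl)-5-methoxy-5-oxopent-3-en-1-yl]-5,5,8a-trimethyl-1,2,4a,5,6,7,8,8a-octahydronaphthalene-2-carboxylate, via alkylborane 19 (not isolated)
Conditions: 9-BBN, THF, 23 to 45 °C; then 18, Pd(dppf)Cl2 (5 mol %), AsPh3, Cs2CO3, DMF–H2O, 23 °C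
Reagents that add atoms: none
Why: 9-BBN should add only to the terminal vinyl group (boron at C12) and not to the cis-disubstituted ring alkene, and the B-alkyl Suzuki–Miyaura coupling with 18 proceeds with retention of alkene geometry, so the ester ends cis to the chain and trans to the acetoxymethyl group as in 20.

**Compound list**

1 | (but-3-en-1-yloxy)(tert-butyl)dimethylsilane | C=CCCO[Si](C)(C)C(C)(C)C | starting material
2 | allyl methyl carbonate | C=CCOC(=O)OC | starting material
3 | (E)-5-[(tert-butyldimethylsilyl)oxy]pent-2-en-1-yl methyl carbonate | COC(=O)OC/C=C/CCO[Si](C)(C)C(C)(C)C | intermediate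
4 | 2,2,6-trimethylcyclohexan-1-one (racemic) | CC1CCCC(C)(C)C1=O | starting material
5 | (S)-2-[(S)-5-[(tert-butyldimethylsilyl)oxy]pent-1-en-3-yl]-2,6,6-trimethylcyclohexan-1-one | C=C[C@@H]([C@]1(C)CCCC(C)(C)C1=O)CCO[Si](C)(C)C(C)(C)C | intermediate
6 | (S)-3-[(S)-1,3,3-trimethyl-2-oxocyclohexyl]pent-4-enoic acid | C=C[C@@H]([C@]1(C)CCCC(C)(C)C1=O)CC(=O)O | intermediate
7 | methyl (S)-3-[(S)-1,3,3-trimethyl-2-oxocyclohexyl]pent-4-enoate | C=C[C@@H]([C@]1(C)CCCC(C)(C)C1=O)CC(=O)OC | intermediate
8 | 1-acetylimidazole | CC(=O)n1ccnc1 | starting material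
9 | beta-keto ester: 2-acetyl derivative of 7 (C8 epimers, C9 and C10 as in 7) | C=C[C@@H]([C@]1(C)CCCC(C)(C)C1=O)C(C(C)=O)C(=O)OC | intermediate
10 | aldol adduct: ring B closed, tertiary C5 alcohol, C7 ketone (C5 and C8 unassigned) | C=C[C@@H]1C(C(=O)OC)C(=O)CC2(O)C(C)(C)CCC[C@@]12C | intermediate
11 | methyl (1R,2R,8aS)-1-ethenyl-5,5,8a-trimethyl-3-oxo-1,2,3,5,6,7,8,8a-octahydronaphthalene-2-carboxylate (keto form; C8 ester trans to C9 vinyl) | C=C[C@@H]1[C@@H](C(=O)OC)C(=O)C=C2C(C)(C)CCC[C@@]12C | intermediate
12 | methyl (1R,2R,3R,8aS)-1-ethenyl-3-hydroxy-5,5,8a-trimethyl-1,2,3,5,6,7,8,8a-octahydronaphthalene-2-carboxylate (C7 hydroxyl cis to C10 methyl) | C=C[C@@H]1[C@@H](C(=O)OC)[C@H](O)C=C2C(C)(C)CCC[C@@]12C | intermediate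
13 | sulfonylhydrazone adduct: C7 carries N(2-nitrobenzenesulfonyl)–N=CMe2, inverted, anti to C10 methyl | C=C[C@@H]1[C@@H](C(=O)OC)[C@@H](N(N=C(C)C)S(=O)(=O)c3ccccc3[N+](=O)[O-])C=C2C(C)(C)CCC[C@@]12C | intermediate
14 | allylic diazene: C7–N=NH, nitrogen anti to C10 methyl | C=C[C@@H]1[C@@H](C(=O)OC)[C@@H](N=N)C=C2C(C)(C)CCC[C@@]12C | intermediate
15 | methyl (1R,2S,4aR,8aS)-1-ethenyl-5,5,8a-trimethyl-1,2,4a,5,6,7,8,8a-octahydronaphthalene-2-carboxylate | C=C[C@@H]1[C@@H](C(=O)OC)C=C[C@@H]2C(C)(C)CCC[C@@]12C | intermediate
16 | methyl 4-hydroxybut-2-ynoate | COC(=O)C#CCO | starting material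
17 | methyl (Z)-4-hydroxy-3-iodobut-2-enoate | COC(=O)/C=C(\I)CO | intermediate
18 | methyl (Z)-4-acetoxy-3-iodobut-2-enoate | COC(=O)/C=C(\I)COC(C)=O | intermediate
19 | alkylborane: 9-BBN adduct of 15 with boron on C12 | B1(CC[C@@H]2[C@@H](C(=O)OC)C=C[C@@H]3C(C)(C)CCC[C@@]23C)C4CCCC1CCC4 | intermediate
20 | methyl (1R,2S,4aR,8aS)-1-[(3E)-3-(acetoxymethyl)-5-methoxy-5-oxopent-3-en-1-yl]-5,5,8a-trimethyl-1,2,4a,5,6,7,8,8a-octahydronaphthalene-2-carboxylate | COC(=O)/C=C(\CC[C@@H]1[C@@H](C(=O)OC)C=C[C@@H]2C(C)(C)CCC[C@@]12C)COC(C)=O | target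

**Step count.** Total: 9 steps. Longest linear sequence: 7 steps (steps 1, 2, 3, 4, 5, 6 and 9).

**Steps most likely to fail**

Step 2. What may go wrong: sluggish attack of the hindered tetrasubstituted enolate on an alkyl-substituted allyl complex, or selection of the enolate face in the opposite sense, which would pair the correct C10 with the wrong C9. The fallback sets out from 3 and 4 and returns at 20. The allylation is run with the ligand antipode so that the other diastereomer, ketone F1 (C10 as in 5, C9 inverted), is formed, and the two arms on C9 exchange their roles. Hydroboration–oxidation of the vinyl group (9-BBN; NaOH, H2O2) gives primary alcohol F2. Oxidation (TEMPO, PhI(OAc)2, MeCN–H2O) and TMSCHN2 give keto ester F3, in which the former vinyl carbons are C8 and C17. The same acylation–aldol annulation with 8 gives enone F4, Luche reduction gives allylic alcohol F5, and the diazene transposition gives silyl ether F6, whose C11 and C12 are already saturated. HF·pyridine frees alcohol F7; Ph3P, I2 and imidazole give iodide F8; zinc insertion (Zn, LiCl, THF) and Negishi coupling with 18 (Pd2(dba)3, SPhos) join C12 to C13 and reach 20.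

Step 4. What may go wrong: O-acylation or incomplete C-acylation of the ester enolate, or reversal of the aldol addition at the very hindered C5 carbonyl before water is lost. The fallback sets out from 7 and returns at 11. The lithium enolate of 7 is added to diethyl vinylphosphonate, and the phosphonate carbanion so formed olefinates the C5 ketone in the same flask (Michael addition, then intramolecular Horner–Wadsworth–Emmons reaction). This again joins C8 to C7 and C6 to C5 in one operation and gives alkene F9, with a C5=C6 double bond and a C7 methylene group. Allylic oxidation at C7, the only allylic methylene of that ring alkene (CrO3, 3,5-dimethylpyrazole, CH2Cl2, −20 °C), then gives 11.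

Step 6. What may go wrong: elimination across C7–C8 of the activated β-hydroxy ester to a dienoate, or slow displacement at the secondary C7 next to the ester-bearing C8. The fallback sets out from 12 and returns at 15. Alcohol 12 is converted into methyl carbonate F10 (ClCO2Me, pyridine). Palladium-catalysed formate reduction (Pd(OAc)2, PBu3, HCO2H, Et3N, THF) ionises the carbonate with inversion to an allyl–palladium complex on the face anti to the C10 methyl and delivers hydride from the metal to the more substituted terminus C5, giving the same trans-fused C6=C7 alkene 15.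

**Further compounds**

F1 | step 2 | ketone: (S)-2-[(R)-5-[(tert-butyldimethylsilyl)oxy]pent-1-en-3-yl]-2,6,6-trimethylcyclohexan-1-one (C9 epimer of 5) | CC(C)(C)[Si](C)(C)OCC[C@@H]([C@]1(C)CCCC(C)(C)C1=O)C=C
F2 | step 2 | primary alcohol: hydroboration–oxidation product of F1 (C17 hydroxyl) | CC(C)(C)[Si](C)(C)OCC[C@@H]([C@]1(C)CCCC(C)(C)C1=O)CCO
F3 | step 2 | keto ester: C8–C17 methyl ester arm and C11–C12 silyloxyethyl arm on C9 | CC(C)(C)[Si](C)(C)OCC[C@@H]([C@]1(C)CCCC(C)(C)C1=O)CC(=O)OC
F4 | step 2 | enone: analogue of 11 with 2-(silyloxy)ethyl at C9 | CC(C)(C)[Si](C)(C)OCC[C@@H]1[C@@H](C(=O)OC)C(=O)C=C2C(C)(C)CCC[C@@]12C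
F5 | step 2 | allylic alcohol: analogue of 12 with 2-(silyloxy)ethyl at C9 | CC(C)(C)[Si](C)(C)OCC[C@@H]1[C@@H](C(=O)OC)[C@H](O)C=C2C(C)(C)CCC[C@@]12C
F6 | step 2 | silyl ether: analogue of 15 with 2-(silyloxy)ethyl at C9 | CC(C)(C)[Si](C)(C)OCC[C@@H]1[C@@H](C(=O)OC)C=C[C@@H]2C(C)(C)CCC[C@@]12C
F7 | step 2 | alcohol: C12 primary alcohol from F6 | OCC[C@@H]1[C@@H](C(=O)OC)C=C[C@@H]2C(C)(C)CCC[C@@]12C
F8 | step 2 | iodide: C12 primary iodide from F7 | ICC[C@@H]1[C@@H](C(=O)OC)C=C[C@@H]2C(C)(C)CCC[C@@]12C
F9 | step 4 | alkene: C5=C6 ring B ester with C7 methylene (C8 epimers) | C=C[C@@H]1C(C(=O)OC)CC=C2C(C)(C)CCC[C@@]12C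
F10 | step 6 | methyl carbonate: C7 methyl carbonate of 12 | C=C[C@@H]1[C@@H](C(=O)OC)[C@H](OC(=O)OC)C=C2C(C)(C)CCC[C@@]12C
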